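**Strategy.** Ring A is a phloroglucinol whose C1, lying between the hydroxyl-bearing C2 and C6, carries the ether oxygen to ring B. Its six carbons are therefore a tri-acetate chain whose last carbon bears an aryloxy substituent. The route cuts the A-C1 to A-C2 bond. In one operation methoxide releases this chain from a 6-(aryloxymethyl)-4-methoxy-2-pyranone and folds it by Claisen condensation into the aromatic ring. The crowded A-O-B ether is thus already in place, made by ordinary O-alkylation of a phenol. The precursor is the pyranone whose C6 methylene bears the benzyl-protected ring B phenoxy group. Rings C, D and E are attached afterwards as one fragment by palladium-catalysed etherification.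

Key step: step 5

Assumption: rings are lettered A to E in the order in which they occur in the target SMILES, and the two bromobenzaldehydes used for rings C and D are taken as purchasable alongside the methoxypyranone, the salicylaldehyde and 3,4,5-trimethoxyphenol.

**Fragment A-B**

Step 1
Reactants: 1 4-methoxy-6-methyl-2H-pyran-2-one
Product: 2 6-(bromomethyl)-4-methoxy-2H-pyran-2-one
Conditions: NBS, (PhCO2)2 (cat.), CCl4, reflux
Reagents that add atoms: N-bromosuccinimide, O=C1CCC(=O)N1Br
Why: Wohl-Ziegler bromination, in which radical-chain hydrogen abstraction in a non-polar solvent occurs at the C6 methyl group (its radical is delocalised over the pyranone diene) while ionic bromination at C3 is suppressed.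

Step 2
Reactants: 2 6-(bromomethyl)-4-methoxy-2H-pyran-2-one; 3 2-hydroxy-4,6-dimethoxybenzaldehyde
Product: 4 2,4-dimethoxy-6-[(4-methoxy-2-oxo-2H-pyran-6-yl)methoxy]benzaldehyde
Conditions: K2CO3, DMF, rt to 50 °C
Reagents that add atoms: none
Why: Williamson ether synthesis, in which the acidic hydrogen-bonded phenol of 3 is deprotonated by carbonate and displaces the activated primary bromide of 2 by SN2, the base being too weak to open the lactone.

Step 3
Reactants: 4 2,4-dimethoxy-6-[(4-methoxy-2-oxo-2H-pyran-6-yl)methoxy]benzaldehyde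
Product: 6 6-[(2-hydroxy-3,5-dimethoxyphenoxy)methyl]-4-methoxy-2H-pyran-2-one, via aryl formate 5 (not isolated)
Conditions: mCPBA, CH2Cl2, 0 °C to rt; then Et3N, MeOH, rt
Reagents that add atoms: 3-chloroperoxybenzoic acid, OOC(=O)c1cccc(Cl)c1
Why: Baeyer-Villiger oxidation, in which the 2,4,6-trioxygenated aryl group migrates in preference to hydride to give the aryl formate, which amine-catalysed methanolysis cleaves without touching the lactone; the electron-poor pyranone double bonds should not be epoxidised.

Step 4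
Reactants: 6 6-[(2-hydroxy-3,5-dimethoxyphenoxy)methyl]-4-methoxy-2H-pyran-2-one
Product: 7 6-{[2-(benzyloxy)-3,5-dimethoxyphenoxy]methyl}-4-methoxy-2H-pyran-2-one
Conditions: BnBr, K2CO3, DMF, rt
Reagents that add atoms: benzyl bromide, BrCc1ccccc1
Why: Williamson benzylation of the only free phenol, installing a group that is inert to methoxide and can later be removed by hydrogenolysis in the presence of methyl ethers.

Step 5
Reactants: 7 6-{[2-(benzyloxy)-3,5-dimethoxyphenoxy]methyl}-4-methoxy-2H-pyran-2-one
Product: 9 2-[2-(benzyloxy)-3,5-dimethoxyphenoxy]-5-methoxybenzene-1,3-diol, via open-chain keto ester 8 (not isolated)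
Conditions: NaOMe (excess), MeOH, reflux, argon; then aq. HCl
Reagents that add atoms: none
Why: Methoxide adds to the lactone carbonyl of 7 and the ring opens to the enolate of keto ester 8, whose central carbonyl stays masked as the methyl enol ether; proton exchange then populates the enolate at the carbon bearing the aryloxy group (more acidic than a plain methyl ketone position), and this carbon attacks the methyl ester in an intramolecular Claisen (Dieckmann-type) condensation that forms the A-C1 to A-C2 bond. Loss of methoxide and enolisation of the resulting cyclohexenedione give the aromatic resorcinol, and formation of its phenoxide should make the sequence irreversible. The closest known reaction type is the alkoxide-induced conversion of 4-methoxy-6-alkyl-2-pyranones into phloroglucinol monomethyl ethers. Ring A closes in a 6-(enolendo)-exo-trig mode, a favoured closure, since both enolate carbons (the former ketone carbon and the aryloxy-bearing carbon) lie inside the new ring. No stereocentre is created. The step needs chemoselective attack at the lactone and a cis enoate: methoxide makes ester exchange and addition-elimination at the C4 enol ether degenerate, the ring origin of the enoate holds the ester and the ketone side chain cis, and the benzyl, methyl and aryl ethers are inert to methoxide.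

Step 6
Reactants: 9 2-[2-(benzyloxy)-3,5-dimethoxyphenoxy]-5-methoxybenzene-1,3-diol
Product: 10 2-(benzyloxy)-1,5-dimethoxy-3-(2,4,6-trimethoxyphenoxy)benzene
Conditions: MeI, K2CO3, DMF, rt
Reagents that add atoms: iodomethane, CI
Why: Williamson O-methylation of the two ring A phenols, each with only one ortho substituent, so that ring A carries the same ether type as all other hydroxyls awaiting the final deprotection.

Step 7
Reactants: 10 2-(benzyloxy)-1,5-dimethoxy-3-(2,4,6-trimethoxyphenoxy)benzene
Product: 11 2,4-dimethoxy-6-(2,4,6-trimethoxyphenoxy)phenol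
Conditions: H2 (1 atm), Pd/C, EtOAc-MeOH, rt
Reagents that add atoms: none
Why: Catalytic hydrogenolysis cleaves only the benzylic C-O bond and frees the hydroxyl at B-C2, methyl and diaryl ethers being inert.

**Fragment C-D-E**

Step 8
Reactants: 12 2-bromo-3,4,5-trimethoxybenzaldehyde; 13 3,4,5-trimethoxyphenol
Product: 14 3,4,5-trimethoxy-2-(3,4,5-trimethoxyphenoxy)benzaldehyde
Conditions: CuI (10 mol %), picolinic acid (20 mol %), K3PO4, DMSO, 90 °C, argon
Reagents that add atoms: none
Why: Ullmann-type copper-catalysed diaryl ether synthesis, in which the ortho-formyl group activates the bromide, the unhindered electron-rich phenol 13 is a good nucleophile, and the picolinic acid ligand permits coupling at a doubly ortho-substituted carbon.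

Step 9
Reactants: 14 3,4,5-trimethoxy-2-(3,4,5-trimethoxyphenoxy)benzaldehyde
Product: 16 3,4,5-trimethoxy-2-(3,4,5-trimethoxyphenoxy)phenol, via aryl formate 15 (not isolated)
Conditions: mCPBA, CH2Cl2, 0 °C to rt; then Et3N, MeOH, rt
Reagents that add atoms: 3-chloroperoxybenzoic acid, OOC(=O)c1cccc(Cl)c1
Why: Baeyer-Villiger oxidation, in which the ring D aryl group (ortho-aryloxy, para-methoxy) migrates readily, turning the formyl carbon into the oxygen at D-C1 after methanolysis of the formate.

Step 10
Reactants: 16 3,4,5-trimethoxy-2-(3,4,5-trimethoxyphenoxy)phenol; 17 4-bromo-3,5-dimethoxybenzaldehyde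
Product: 18 3,5-dimethoxy-4-[3,4,5-trimethoxy-2-(3,4,5-trimethoxyphenoxy)phenoxy]benzaldehyde
Conditions: Pd(OAc)2 (3 mol %), tBuXPhos (5 mol %), K3PO4, toluene, 100 °C
Reagents that add atoms: none
Why: Buchwald-Hartwig-type palladium-catalysed C-O coupling, in which the para-formyl group makes bromide 17 electron-poor (favouring oxidative addition and C-O reductive elimination) and the bulky di-tert-butyl biaryl phosphine is the ligand class that delivers tri-ortho-substituted diaryl ethers, while K3PO4 spares the aldehyde.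

Step 11
Reactants: 18 3,5-dimethoxy-4-[3,4,5-trimethoxy-2-(3,4,5-trimethoxyphenoxy)phenoxy]benzaldehyde
Product: 20 3,5-dimethoxy-4-[3,4,5-trimethoxy-2-(3,4,5-trimethoxyphenoxy)phenoxy]phenol, via aryl formate 19 (not isolated)
Conditions: mCPBA, CH2Cl2, 0 °C to rt; then Et3N, MeOH, rt
Reagents that add atoms: 3-chloroperoxybenzoic acid, OOC(=O)c1cccc(Cl)c1
Why: Baeyer-Villiger oxidation of a 4-aryloxy-3,5-dimethoxybenzaldehyde, whose para-oxygenated aryl group migrates as in the 3,4,5-trimethoxybenzaldehyde series, placing the oxygen at C1 of ring C.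

Step 12
Reactants: 20 3,5-dimethoxy-4-[3,4,5-trimethoxy-2-(3,4,5-trimethoxyphenoxy)phenoxy]phenol
Product: 21 3,5-dimethoxy-4-[3,4,5-trimethoxy-2-(3,4,5-trimethoxyphenoxy)phenoxy]phenyl trifluoromethanesulfonate
Conditions: Tf2O, pyridine, CH2Cl2, 0 °C
Reagents that add atoms: trifluoromethanesulfonic anhydride, O=S(=O)(OS(=O)(=O)C(F)(F)F)C(F)(F)F
Why: O-sulfonylation of the phenol gives an aryl triflate, a pseudohalide for palladium catalysis at the unhindered C1 of ring C.

**Union and deprotection**

Step 13
Reactants: 11 2,4-dimethoxy-6-(2,4,6-trimethoxyphenoxy)phenol; 21 3,5-dimethoxy-4-[3,4,5-trimethoxy-2-(3,4,5-trimethoxyphenoxy)phenoxy]phenyl trifluoromethanesulfonate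
Product: 22 1,3-dimethoxy-5-[2,4-dimethoxy-6-(2,4,6-trimethoxyphenoxy)phenoxy]-2-[3,4,5-trimethoxy-2-(3,4,5-trimethoxyphenoxy)phenoxy]benzene
Conditions: Pd2(dba)3 (2.5 mol %), tBuXPhos (6 mol %), K3PO4, toluene, 100 °C
Reagents that add atoms: none
Why: Palladium-catalysed C-O coupling of an aryl triflate with a phenol, in which the electrophilic carbon of ring C has two ortho hydrogens so that hindrance lies only on the phenol side (tolerated by bulky biaryl phosphines), and the insoluble weak base in toluene limits S-O cleavage of the triflate.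

Step 14
Reactants: 22 1,3-dimethoxy-5-[2,4-dimethoxy-6-(2,4,6-trimethoxyphenoxy)phenoxy]-2-[3,4,5-trimethoxy-2-(3,4,5-trimethoxyphenoxy)phenoxy]benzene
Product: 23 5-[2,4-dihydroxy-6-(2,4,6-trihydroxyphenoxy)phenoxy]-2-[3,4,5-trihydroxy-2-(3,4,5-trihydroxyphenoxy)phenoxy]benzene-1,3-diol (target)
Conditions: BBr3 (excess), CH2Cl2, -78 °C to rt; then H2O, argon
Reagents that add atoms: none
Why: Lewis acid cleavage of aryl methyl ethers, in which BBr3 coordinates each methoxy oxygen and bromide removes the methyl group, whereas the diaryl ether bonds offer no alkyl carbon for attack and should survive; hydrolysis of the aryl borates releases the thirteen phenols.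

**Compound list**

1 | 4-methoxy-6-methyl-2H-pyran-2-one | COC1=CC(=O)OC(C)=C1 | starting material
2 | 6-(bromomethyl)-4-methoxy-2H-pyran-2-one | COC1=CC(=O)OC(CBr)=C1 | intermediate
3 | 2-hydroxy-4,6-dimethoxybenzaldehyde | COc1cc(O)c(C=O)c(OC)c1 | starting material
4 | 2,4-dimethoxy-6-[(4-methoxy-2-oxo-2H-pyran-6-yl)methoxy]benzaldehyde | COC1=CC(=O)OC(COc2cc(OC)cc(OC)c2C=O)=C1 | intermediate
5 | 2,4-dimethoxy-6-[(4-methoxy-2-oxo-2H-pyran-6-yl)methoxy]phenyl formate | COC1=CC(=O)OC(COc2cc(OC)cc(OC)c2OC=O)=C1 | intermediate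
6 | 6-[(2-hydroxy-3,5-dimethoxyphenoxy)methyl]-4-methoxy-2H-pyran-2-one | COC1=CC(=O)OC(COc2cc(OC)cc(OC)c2O)=C1 | intermediate
7 | 6-{[2-(benzyloxy)-3,5-dimethoxyphenoxy]methyl}-4-methoxy-2H-pyran-2-one | COC1=CC(=O)OC(COc2cc(OC)cc(OC)c2OCc2ccccc2)=C1 | intermediate
8 | methyl (2E)-6-[2-(benzyloxy)-3,5-dimethoxyphenoxy]-3-methoxy-5-oxohex-2-enoate (ester and ketone chain cis) | COC(=O)/C=C(OC)\CC(=O)COc1cc(OC)cc(OC)c1OCc1ccccc1 | intermediate
9 | 2-[2-(benzyloxy)-3,5-dimethoxyphenoxy]-5-methoxybenzene-1,3-diol | COc1cc(O)c(Oc2cc(OC)cc(OC)c2OCc2ccccc2)c(O)c1 | intermediate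
10 | 2-(benzyloxy)-1,5-dimethoxy-3-(2,4,6-trimethoxyphenoxy)benzene | COc1cc(OC)c(Oc2cc(OC)cc(OC)c2OCc2ccccc2)c(OC)c1 | intermediate
11 | 2,4-dimethoxy-6-(2,4,6-trimethoxyphenoxy)phenol | COc1cc(OC)c(Oc2cc(OC)cc(OC)c2O)c(OC)c1 | intermediate
12 | 2-bromo-3,4,5-trimethoxybenzaldehyde | COc1cc(C=O)c(Br)c(OC)c1OC | starting material
13 | 3,4,5-trimethoxyphenol | COc1cc(O)cc(OC)c1OC | starting material
14 | 3,4,5-trimethoxy-2-(3,4,5-trimethoxyphenoxy)benzaldehyde | COc1cc(C=O)c(Oc2cc(OC)c(OC)c(OC)c2)c(OC)c1OC | intermediate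
15 | 3,4,5-trimethoxy-2-(3,4,5-trimethoxyphenoxy)phenyl formate | COc1cc(OC=O)c(Oc2cc(OC)c(OC)c(OC)c2)c(OC)c1OC | intermediate
16 | 3,4,5-trimethoxy-2-(3,4,5-trimethoxyphenoxy)phenol | COc1cc(O)c(Oc2cc(OC)c(OC)c(OC)c2)c(OC)c1OC | intermediate
17 | 4-bromo-3,5-dimethoxybenzaldehyde | COc1cc(C=O)cc(OC)c1Br | starting material
18 | 3,5-dimethoxy-4-[3,4,5-trimethoxy-2-(3,4,5-trimethoxyphenoxy)phenoxy]benzaldehyde | COc1cc(C=O)cc(OC)c1Oc1cc(OC)c(OC)c(OC)c1Oc1cc(OC)c(OC)c(OC)c1 | intermediate
19 | 3,5-dimethoxy-4-[3,4,5-trimethoxy-2-(3,4,5-trimethoxyphenoxy)phenoxy]phenyl formate | COc1cc(OC=O)cc(OC)c1Oc1cc(OC)c(OC)c(OC)c1Oc1cc(OC)c(OC)c(OC)c1 | intermediate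
20 | 3,5-dimethoxy-4-[3,4,5-trimethoxy-2-(3,4,5-trimethoxyphenoxy)phenoxy]phenol | COc1cc(O)cc(OC)c1Oc1cc(OC)c(OC)c(OC)c1Oc1cc(OC)c(OC)c(OC)c1 | intermediate
21 | 3,5-dimethoxy-4-[3,4,5-trimethoxy-2-(3,4,5-trimethoxyphenoxy)phenoxy]phenyl trifluoromethanesulfonate | COc1cc(OS(=O)(=O)C(F)(F)F)cc(OC)c1Oc1cc(OC)c(OC)c(OC)c1Oc1cc(OC)c(OC)c(OC)c1 | intermediate
22 | 1,3-dimethoxy-5-[2,4-dimethoxy-6-(2,4,6-trimethoxyphenoxy)phenoxy]-2-[3,4,5-trimethoxy-2-(3,4,5-trimethoxyphenoxy)phenoxy]benzene (tridecamethyl ether of the target) | COc1cc(OC)c(Oc2cc(OC)cc(OC)c2Oc2cc(OC)c(Oc3cc(OC)c(OC)c(OC)c3Oc3cc(OC)c(OC)c(OC)c3)c(OC)c2)c(OC)c1 | intermediate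
23 | 5-[2,4-dihydroxy-6-(2,4,6-trihydroxyphenoxy)phenoxy]-2-[3,4,5-trihydroxy-2-(3,4,5-trihydroxyphenoxy)phenoxy]benzene-1,3-diol (no stereocentres) | Oc1cc(O)c(Oc2cc(O)cc(O)c2Oc2cc(O)c(Oc3cc(O)c(O)c(O)c3Oc3cc(O)c(O)c(O)c3)c(O)c2)c(O)c1 | target

**Step count and risk**

Total: 14 steps. Longest linear sequence: 9 steps (steps 1 to 7, then 13 and 14). The C-D-E branch contributes 5 steps (8 to 12) before the union.

Steps most likely to fail:

1. Step 5. The ring-opened keto ester may fail to C-acylate: the extended dienolate formed on lactone opening is the resting state, and reclosure to the pyranone or retro-Claisen cleavage of the ketone by methoxide could outrun enolisation at the aryloxy-bearing carbon. The fallback makes the A-O-B ether by cross-coupling instead of building ring A; it sets out from 3 and returns to the route at 11. Compound 3 is converted with Tf2O and pyridine into 2-formyl-3,5-dimethoxyphenyl trifluoromethanesulfonate F1. Palladium-catalysed C-O coupling of this ortho-formyl-activated triflate with purchased 2,4,6-trimethoxyphenol (Pd(OAc)2, tBuXPhos, K3PO4, toluene, 100 °C) should give 2,4-dimethoxy-6-(2,4,6-trimethoxyphenoxy)benzaldehyde F2. Baeyer-Villiger oxidation with mCPBA then gives 2,4-dimethoxy-6-(2,4,6-trimethoxyphenoxy)phenyl formate F3, and methanolysis with Et3N in MeOH delivers 11.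

2. Step 13. With two electron-rich partners the C-O reductive elimination may be slow, so that transfer or hydrolysis of the triflyl group and reduction of the aryl-palladium species compete. The fallback inverts the roles of the metals and uses an oxidative copper coupling; it sets out from 21 and returns at 22. Miyaura borylation of 21 (B2pin2, PdCl2(dppf), KOAc, dioxane, 80 °C) should give 2-{3,5-dimethoxy-4-[3,4,5-trimethoxy-2-(3,4,5-trimethoxyphenoxy)phenoxy]phenyl}-4,4,5,5-tetramethyl-1,3,2-dioxaborolane F4. Cleavage of the pinacol ester with NaIO4 and NH4OAc in aqueous acetone gives {3,5-dimethoxy-4-[3,4,5-trimethoxy-2-(3,4,5-trimethoxyphenoxy)phenoxy]phenyl}boronic acid F5. Chan-Lam coupling of this boronic acid with phenol 11 (Cu(OAc)2, pyridine, 4 Å molecular sieves, CH2Cl2, air, rt), a method suited to doubly ortho-substituted phenols and unhindered arylboronic acids, then gives 22.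

3. Step 14. Cleavage of thirteen methyl ethers may stop at partially methylated stages, and the free polyphenol may oxidise in air during isolation. The fallback isolates the product as a stable derivative and releases it under non-oxidising acidic conditions; it sets out from 22 and returns at 23. The crude material from the BBr3 treatment is acetylated directly (Ac2O, pyridine, rt) to the tridecaacetate of the target F6, which can be chromatographed, and from which under-cleaved material can be separated and resubmitted. Acid-catalysed methanolysis of F6 (catalytic AcCl in MeOH, rt, argon) followed by evaporation then gives 23 without exposure of phenoxides to air.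

**Further compounds**

F1 | step 5 | 2-formyl-3,5-dimethoxyphenyl trifluoromethanesulfonate | COc1cc(OC)c(C=O)c(OS(=O)(=O)C(F)(F)F)c1
F2 | step 5 | 2,4-dimethoxy-6-(2,4,6-trimethoxyphenoxy)benzaldehyde | COc1cc(OC)c(C=O)c(Oc2c(OC)cc(OC)cc2OC)c1
F3 | step 5 | 2,4-dimethoxy-6-(2,4,6-trimethoxyphenoxy)phenyl formate | COc1cc(OC)c(OC=O)c(Oc2c(OC)cc(OC)cc2OC)c1
F4 | step 13 | 2-{3,5-dimethoxy-4-[3,4,5-trimethoxy-2-(3,4,5-trimethoxyphenoxy)phenoxy]phenyl}-4,4,5,5-tetramethyl-1,3,2-dioxaborolane | COc1cc(B2OC(C)(C)C(C)(C)O2)cc(OC)c1Oc1cc(OC)c(OC)c(OC)c1Oc1cc(OC)c(OC)c(OC)c1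
F5 | step 13 | {3,5-dimethoxy-4-[3,4,5-trimethoxy-2-(3,4,5-trimethoxyphenoxy)phenoxy]phenyl}boronic acid | COc1cc(B(O)O)cc(OC)c1Oc1cc(OC)c(OC)c(OC)c1Oc1cc(OC)c(OC)c(OC)c1
F6 | step 14 | tridecaacetate of the target | CC(=O)Oc1cc(OC(C)=O)c(Oc2cc(OC(C)=O)cc(OC(C)=O)c2Oc2cc(OC(C)=O)c(Oc3cc(OC(C)=O)c(OC(C)=O)c(OC(C)=O)c3Oc3cc(OC(C)=O)c(OC(C)=O)c(OC(C)=O)c3)c(OC(C)=O)c2)c(OC(C)=O)c1
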